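A direct plan would resolve racemic 2-methylhept-1-en-6-yn-3-ol A1 to the (R)-alcohol A2 by Sharpless kinetic resolution and would silylate A2 to the silyl ether A3.
Cp2ZrCl2-catalysed methylalumination of A3 with Al(CH3)3 would give the (E)-alkenylalane A4, and its capture by the aryloxymethyl chloride A5 of a sinapate ester would form C1–C2 in the coupled ester A6; ester reduction and desilylation of A6 would finish.
Its weakest steps would be:
- the kinetic resolution of A1 to A2, which would give up at least half of the enynol;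
- the making of A5 by chlorinative cleavage of an O,S-acetal beside an electron-rich cinnamate, because this chloromethyl aryl ether would be labile and usable only crude;
- the capture of A4 by A5 to give A6, which would lack precedent and would compete with methyl transfer and with attack on the enoate.

The proposed route disconnects C4–C5 (chain numbered from C1 at OCH2 to C8 at =CH2). The C2=C3 alkene and the C6 oxygen stand in the γ,δ-unsaturated carbonyl relationship of a Claisen product, and C6 is flanked by the C7=C8 isopropenyl group. A ketal Claisen rearrangement of a racemic aryloxymethyl isopropenyl carbinol with the dimethyl ketal of methyl isopropenyl ketone would form C4–C5, set the (E)-C2=C3 alkene and deliver the C6 enone in one operation. Reagent-controlled reduction of that ketone would then set the only stereocentre. No resolution, no chloromethyl ether, no organoalane capture and no protecting group would be needed.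

Key step: step 4

Step 1
Reactants: 1 methacrolein (2-methylprop-2-enal)
Product: 2 (±)-2-(prop-1-en-2-yl)oxirane
Conditions: (CH3)3S+ I− (1.2 equiv), NaH (1.2 equiv), DMSO–THF, −5 °C; then 1, −5 → 20 °C; water, pentane extraction, fractional distillation
Reagents that add atoms: trimethylsulfonium iodide C[S+](C)C.[I-]
Why: Corey–Chaykovsky epoxidation, in which the unstabilised sulfonium ylide should add 1,2 to the enal carbonyl and the betaine close to the oxirane with loss of dimethyl sulfide; the racemate suffices because this carbon becomes sp2 in step 4.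

Step 2
Reactants: 3 methyl sinapate [methyl (E)-3-(4-hydroxy-3,5-dimethoxyphenyl)prop-2-enoate]; 2 (±)-2-(prop-1-en-2-yl)oxirane
Product: 4 (±)-methyl (E)-3-[4-(2-hydroxy-3-methylbut-3-enoxy)-3,5-dimethoxyphenyl]prop-2-enoate
Conditions: 2 (2 equiv), K2CO3 (0.2 equiv), DMF, 70 °C, sealed vessel
Reagents that add atoms: none
Why: Base-mediated ring opening of a monosubstituted epoxide by a phenoxide, which should attack the unsubstituted CH2 in an SN2 manner and so form the aryl–O–C1 bond and the secondary allylic alcohol without touching the enoate.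

Step 3
Reactants: 5 3-methylbut-3-en-2-one (methyl isopropenyl ketone)
Product: 6 3,3-dimethoxy-2-methylbut-1-ene
Conditions: HC(OCH3)3 (1.2 equiv), CH3OH (1 equiv), p-toluenesulfonic acid (0.5 mol %), 0 → 20 °C; NaOCH3 quench; distillation from K2CO3
Reagents that add atoms: trimethyl orthoformate COC(OC)OC
Why: Acid-catalysed ketalisation driven by the orthoformate, run cold with little acid and a basic quench so that ketal formation should outrun conjugate addition of methanol to the α-methyl enone.

Step 4
Reactants: 4 (±)-methyl (E)-3-[4-(2-hydroxy-3-methylbut-3-enoxy)-3,5-dimethoxyphenyl]prop-2-enoate; 6 3,3-dimethoxy-2-methylbut-1-ene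
Product: 9 methyl (E)-3-[4-[(2E)-3,7-dimethyl-6-oxoocta-2,7-dienoxy]-3,5-dimethoxyphenyl]prop-2-enoate, via mixed methyl allyl ketal 7 (not isolated), via allyl 3-methylbuta-1,3-dien-2-yl ether 8 (not isolated)
Conditions: 6 (4 equiv), 2,4-dinitrophenol (5 mol %), 2,6-di-tert-butyl-4-methylphenol (1 mol %), toluene, 110 °C, CH3OH distilled off
Reagents that add atoms: none
Why: Acid-catalysed exchange of the secondary allylic alcohol 4 into ketal 6 should give the mixed ketal 7, which can lose methanol only towards its methyl group and so gives the allyl dienyl ether 8; this should undergo a [3,3]-sigmatropic Claisen rearrangement in which the C4–C5 bond forms, the C2–O bond breaks and the C6 carbonyl appears already flanked by the C7=C8 isopropenyl group. The closest known reaction type is the olefinic ketal Claisen rearrangement of 2-methylallylic secondary alcohols used for head-to-tail isoprenoid chain extension. No ring is closed and no stereocentre is created; the racemic carbinol carbon of 4 becomes the sp2 carbon C2. The step needs E over Z geometry at C2=C3, which the chair transition state should secure because the aryloxymethyl group sits equatorial, the axial position clashing with the isopropenyl group on the oxygen-bearing carbon. It also needs the aliphatic rearrangement to be the only sigmatropic event, which the two ortho methoxy groups and the para substituent secure by blocking an aromatic Claisen rearrangement of the aryl allyl ether formed, and it needs the enoate and the polymerisable enone to survive, which the weak acid, the radical inhibitor and the moderate temperature should secure.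

Step 5
Reactants: 9 methyl (E)-3-[4-[(2E)-3,7-dimethyl-6-oxoocta-2,7-dienoxy]-3,5-dimethoxyphenyl]prop-2-enoate
Product: 10 methyl (E)-3-[4-[(2E,6R)-6-hydroxy-3,7-dimethylocta-2,7-dienoxy]-3,5-dimethoxyphenyl]prop-2-enoate
Conditions: (S)-2-methyl-CBS-oxazaborolidine [(S)-1-methyl-3,3-diphenyltetrahydro-1H,3H-pyrrolo[1,2-c][1,3,2]oxazaborole] (0.2 equiv), catecholborane (1.6 equiv), toluene, −78 °C; CH3OH, then cold aq. Na2CO3 wash
Reagents that add atoms: none
Why: Corey–Bakshi–Shibata reduction, in which the ketone should bind the ring boron with the larger, α-branched sp2 isopropenyl group turned away from the catalyst and receive hydride on the face that gives the (R)-carbinol at C6 (the sense in which this catalyst gives (R)-1-phenylethanol, isopropenyl taking the part of phenyl), while catecholborane at −78 °C should leave the methyl ester and the alkenes alone.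

Step 6
Reactants: 10 methyl (E)-3-[4-[(2E,6R)-6-hydroxy-3,7-dimethylocta-2,7-dienoxy]-3,5-dimethoxyphenyl]prop-2-enoate
Product: 11 (3R,6E)-8-[4-[(E)-3-hydroxyprop-1-enyl]-2,6-dimethoxyphenoxy]-2,6-dimethylocta-1,6-dien-3-ol (target)
Conditions: i-Bu2AlH (4 equiv), CH2Cl2, −78 → −40 °C; aq. potassium sodium tartrate
Reagents that add atoms: none
Why: i-Bu2AlH should reduce the α,β-unsaturated ester by two 1,2-hydride deliveries to the (E)-allylic alcohol, the free C6 hydroxyl merely consuming one equivalent as its aluminium alkoxide, so that the stereocentre, the alkenes and the allyl aryl ether are not involved.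

**Compound list**
1 | methacrolein (2-methylprop-2-enal) | C=C(C)C=O | starting material
2 | (±)-2-(prop-1-en-2-yl)oxirane | C=C(C)C1CO1 | intermediate
3 | methyl sinapate [methyl (E)-3-(4-hydroxy-3,5-dimethoxyphenyl)prop-2-enoate] | COC(=O)/C=C/c1cc(OC)c(O)c(OC)c1 | starting material
4 | (±)-methyl (E)-3-[4-(2-hydroxy-3-methylbut-3-enoxy)-3,5-dimethoxyphenyl]prop-2-enoate | C=C(C)C(O)COc1c(OC)cc(/C=C/C(=O)OC)cc1OC | intermediate
5 | 3-methylbut-3-en-2-one | CC(=O)C(C)=C | starting material
6 | 3,3-dimethoxy-2-methylbut-1-ene | C=C(C)C(C)(OC)OC | intermediate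
7 | methyl (E)-3-[3,5-dimethoxy-4-[2-(2-methoxy-3-methylbut-3-en-2-yl)oxy-3-methylbut-3-enoxy]phenyl]prop-2-enoate (mixed ketal, diastereomer mixture) | C=C(C)C(C)(OC)OC(COc1c(OC)cc(/C=C/C(=O)OC)cc1OC)C(C)=C | intermediate
8 | methyl (E)-3-[3,5-dimethoxy-4-[3-methyl-2-(3-methylbuta-1,3-dien-2-yloxy)but-3-enoxy]phenyl]prop-2-enoate (racemic) | C=C(C)C(=C)OC(COc1c(OC)cc(/C=C/C(=O)OC)cc1OC)C(C)=C | intermediate
9 | methyl (E)-3-[4-[(2E)-3,7-dimethyl-6-oxoocta-2,7-dienoxy]-3,5-dimethoxyphenyl]prop-2-enoate | C=C(C)C(=O)CC/C(C)=C/COc1c(OC)cc(/C=C/C(=O)OC)cc1OC | intermediate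
10 | methyl (E)-3-[4-[(2E,6R)-6-hydroxy-3,7-dimethylocta-2,7-dienoxy]-3,5-dimethoxyphenyl]prop-2-enoate | C=C(C)[C@H](O)CC/C(C)=C/COc1c(OC)cc(/C=C/C(=O)OC)cc1OC | intermediate
11 | (3R,6E)-8-[4-[(E)-3-hydroxyprop-1-enyl]-2,6-dimethoxyphenoxy]-2,6-dimethylocta-1,6-dien-3-ol (CNP0161487.1) | C=C(C)[C@H](O)CC/C(C)=C/COc1c(OC)cc(/C=C/CO)cc1OC | target

Total step count: 6. Longest linear sequence: 5 steps (steps 1, 2, 4, 5 and 6).

Steps most likely to fail:

Step 4. The ketal exchange may stall at the β-aryloxy secondary carbinol, or the dienyl ether and the enone may be lost to acid-promoted oligomerisation before or after the rearrangement. The fallback sets out from 3 and comes back at 10. O-Alkylation of 3 with geranyl bromide (K2CO3, DMF) would give methyl (E)-3-[4-[(2E)-3,7-dimethylocta-2,6-dienoxy]-3,5-dimethoxyphenyl]prop-2-enoate F1. m-Chloroperbenzoic acid in CH2Cl2 at 0 °C would epoxidise the more electron-rich distal alkene to (±)-methyl (E)-3-[4-[(2E)-5-(3,3-dimethyloxiran-2-yl)-3-methylpent-2-enoxy]-3,5-dimethoxyphenyl]prop-2-enoate F2. H5IO6 in THF–water would cleave this to methyl (E)-3-[3,5-dimethoxy-4-[(2E)-3-methyl-6-oxohex-2-enoxy]phenyl]prop-2-enoate F3. A catalytic asymmetric Nozaki–Hiyama–Kishi coupling of F3 with 2-bromopropene (CrCl2 and NiCl2 as catalysts, Mn, (CH3)3SiCl, a chiral oxazoline–sulfonamide ligand in the enantiomeric form that gives the (R)-carbinol) would then form C6–C7 and give 10.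

Step 3. Conjugate addition of methanol to the enone, or its polymerisation under acid, may outrun ketalisation and leave no usable ketal. The fallback sets out from 4 and comes back at 9. Purchased 3-hydroxy-3-methylbutan-2-one, which cannot undergo conjugate addition, would be ketalised in the same way to 3,3-dimethoxy-2-methylbutan-2-ol F4. Its ketal Claisen rearrangement with 4 under the conditions of step 4 would give the α-hydroxy ketone methyl (E)-3-[4-[(2E)-7-hydroxy-3,7-dimethyl-6-oxooct-2-enoxy]-3,5-dimethoxyphenyl]prop-2-enoate F5. Dehydration of its tertiary alcohol (SOCl2, pyridine, 0 °C) would give 9, the C7=C8 alkene being made after the rearrangement and not before it.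

Step 5. The catalyst may discriminate poorly between the isopropenyl group and the primary alkyl chain, or catecholborane may reduce the enone in the 1,4 sense. The fallback sets out from 9 and comes back at 10. Luche reduction (NaBH4, CeCl3·7H2O, CH3OH, −40 °C) would give the racemic alcohol (±)-methyl (E)-3-[4-[(2E)-6-hydroxy-3,7-dimethylocta-2,7-dienoxy]-3,5-dimethoxyphenyl]prop-2-enoate F6. A Sharpless kinetic resolution (Ti(OCH(CH3)2)4, L-(+)-diisopropyl tartrate, t-BuOOH 0.6 equiv, 4 Å molecular sieves, CH2Cl2, −20 °C) would consume the (S)-enantiomer as the erythro epoxy alcohol methyl (E)-3-[4-[(2E,6S)-6-hydroxy-3-methyl-6-[(2R)-2-methyloxiran-2-yl]hex-2-enoxy]-3,5-dimethoxyphenyl]prop-2-enoate F7 and leave 10.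

**Further compounds**
F1 | step 4 | methyl (E)-3-[4-[(2E)-3,7-dimethylocta-2,6-dienoxy]-3,5-dimethoxyphenyl]prop-2-enoate | CC(C)=CCC/C(C)=C/COc1c(OC)cc(/C=C/C(=O)OC)cc1OC
F2 | step 4 | (±)-methyl (E)-3-[4-[(2E)-5-(3,3-dimethyloxiran-2-yl)-3-methylpent-2-enoxy]-3,5-dimethoxyphenyl]prop-2-enoate | CC1(C)OC1CC/C(C)=C/COc2c(OC)cc(/C=C/C(=O)OC)cc2OC
F3 | step 4 | methyl (E)-3-[3,5-dimethoxy-4-[(2E)-3-methyl-6-oxohex-2-enoxy]phenyl]prop-2-enoate | O=CCC/C(C)=C/COc1c(OC)cc(/C=C/C(=O)OC)cc1OC
F4 | step 3 | 3,3-dimethoxy-2-methylbutan-2-ol | CC(C)(O)C(C)(OC)OC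
F5 | step 3 | methyl (E)-3-[4-[(2E)-7-hydroxy-3,7-dimethyl-6-oxooct-2-enoxy]-3,5-dimethoxyphenyl]prop-2-enoate | CC(C)(O)C(=O)CC/C(C)=C/COc1c(OC)cc(/C=C/C(=O)OC)cc1OC
F6 | step 5 | (±)-methyl (E)-3-[4-[(2E)-6-hydroxy-3,7-dimethylocta-2,7-dienoxy]-3,5-dimethoxyphenyl]prop-2-enoate | C=C(C)C(O)CC/C(C)=C/COc1c(OC)cc(/C=C/C(=O)OC)cc1OC
F7 | step 5 | methyl (E)-3-[4-[(2E,6S)-6-hydroxy-3-methyl-6-[(2R)-2-methyloxiran-2-yl]hex-2-enoxy]-3,5-dimethoxyphenyl]prop-2-enoate | C[C@@]1(CO1)[C@@H](O)CC/C(C)=C/COc2c(OC)cc(/C=C/C(=O)OC)cc2OC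
A1 | direct plan | (±)-2-methylhept-1-en-6-yn-3-ol | C=C(C)C(O)CCC#C
A2 | direct plan | (R)-2-methylhept-1-en-6-yn-3-ol | C=C(C)[C@H](O)CCC#C
A3 | direct plan | (R)-tert-butyldimethyl[(2-methylhept-1-en-6-yn-3-yl)oxy]silane | C=C(C)[C@H](O[Si](C)(C)C(C)(C)C)CCC#C
A4 | direct plan | [(1E,5R)-5-(tert-butyldimethylsilyloxy)-2,6-dimethylhepta-1,6-dien-1-yl]dimethylalumane | C=C(C)[C@H](O[Si](C)(C)C(C)(C)C)CC/C(C)=C/[Al](C)C
A5 | direct plan | ethyl (E)-3-[4-(chloromethoxy)-3,5-dimethoxyphenyl]prop-2-enoate | ClCOc1c(OC)cc(/C=C/C(=O)OCC)cc1OC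
A6 | direct plan | ethyl (E)-3-[4-[(2E,6R)-6-(tert-butyldimethylsilyloxy)-3,7-dimethylocta-2,7-dienoxy]-3,5-dimethoxyphenyl]prop-2-enoate | C=C(C)[C@H](O[Si](C)(C)C(C)(C)C)CC/C(C)=C/COc1c(OC)cc(/C=C/C(=O)OCC)cc1OC
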